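**Plan**

1. Retrosynthetic cuts, in order: the methyl ester and the diol acetonide (end-game adjustments); the ring bond between the C1 ketone (the one next to the ring CH2) and the alkene carbon C2 of the cyclohex-2-ene-1,4-dione; the bond from the quaternary ring carbon C5 to the first chain CH2; in the chain, C12'–C13' (allylboration) and C14'=C15' (cross-metathesis).
2. Enabling feature: C5 carries two CH2–C(=O) groups, the ring C6H2–C1(=O) and the exocyclic CH2–CO2Me, so an open precursor with two CH2–CHO arms is prochiral at C5. C2 is β to the C4 ketone, so C1–C2 is the bond of a 1,4-dicarbonyl that an acyl-anion equivalent at C1 (polarity reversal) can form by 6-endo-dig addition to a C4(=O)–C3≡C2–H ynone.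
3. Forward, chain (steps 1–6): farnesyl acetate → 12-oxo → anti-diol → acetonide → isopropylidene terminus → allylic bromide. Core (steps 7–12): methyl cyclopent-3-ene-1-carboxylate is opened to a symmetric bis-acetal ester (the cyclopentene is a latent 1,5-dialdehyde), alkylated with the bromide, and its ester is turned into an ethynyl ketone.
4. Acetal exchange frees the dialdehyde (step 13). The only ring of the target forms in step 14 by carbene catalysis that selects one of the two diastereotopic arms. The spare CH2CHO arm is the helper and becomes CH2CO2Me (steps 15–16); acid then frees the diol (step 17).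
5. Stereochemistry: the three chain alkenes are E from farnesol and from oxidation of its E-methyl group; C12'/C13' (S,R, anti) come from the chiral allylborane; C5 (R) comes from the chiral triazolium catalyst in the key step.

Key step: step 14

Assumption (step 3): the allylborane made from (−)-α-pinene is taken to attack the aldehyde face that gives 12S, as the parent B-allyl reagent does; if the opposite sense is found, the reagent from (+)-α-pinene is used.
Assumption (step 14): one enantiomer of the triazolium is taken to engage the arm that gives the R quaternary centre of the target; that enantiomer is fixed in a first screen.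
Abbreviation: AGG = (2E,6E,10E,12S,13R)-12,13-(isopropylidenedioxy)-3,7,11,15-tetramethylhexadeca-2,6,10,14-tetraen-1-yl (the chain with its diol as acetonide).

**Route**

Step 1
Reactants: 1 (2E,6E)-farnesyl acetate
Product: 2 (2E,6E,10E)-12-hydroxy-3,7,11-trimethyldodeca-2,6,10-trien-1-yl acetate
Conditions: SeO2 (cat.), t-BuOOH, salicylic acid (cat.), CH2Cl2, 0 °C to rt
Reagents that add atoms: tert-butyl hydroperoxide CC(C)(C)OO (terminal oxidant); selenium dioxide O=[Se]=O (oxygen carrier)
Why: Riley allylic oxidation (ene reaction, then [2,3]-sigmatropic shift) should pick the E-methyl group of the terminal, most electron-rich trisubstituted alkene, the C2=C3 alkene being deactivated by the allylic acetate, and it leaves the new alkene E.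

Step 2
Reactants: 2 (2E,6E,10E)-12-hydroxy-3,7,11-trimethyldodeca-2,6,10-trien-1-yl acetate
Product: 3 (2E,6E,10E)-3,7,11-trimethyl-12-oxododeca-2,6,10-trien-1-yl acetate
Conditions: MnO2, CH2Cl2, rt
Reagents that add atoms: none
Why: Chemoselective MnO2 oxidation of the primary allylic alcohol to the E-enal; any aldehyde already formed in step 1 is the same compound.

Step 3
Reactants: 3 (2E,6E,10E)-3,7,11-trimethyl-12-oxododeca-2,6,10-trien-1-yl acetate
Product: 6 (2E,6E,10E,12S,13R)-3,7,11-trimethylpentadeca-2,6,10,14-tetraene-1,12,13-triol, via boron adduct 4 (not isolated), via diol acetate 5 (not isolated)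
Conditions: B-[(E)-3-(1,3,2-dioxaborinan-2-yl)prop-2-en-1-yl]bis(isopinocampheyl)borane [made in Et2O at 0 °C from (+)-Ipc2BH of (−)-α-pinene and 2-(propa-1,2-dien-1-yl)-1,3,2-dioxaborinane], Et2O, −78 °C; then 3 M NaOH, 30% H2O2, THF/MeOH, 0 °C to rt
Reagents that add atoms: B-[(E)-3-(1,3,2-dioxaborinan-2-yl)prop-2-en-1-yl]bis(isopinocampheyl)borane C[C@@H]1[C@@H](B(C/C=C/B2OCCCO2)[C@H]3C[C@H]4C[C@@H]([C@@H]3C)C4(C)C)C[C@H]5C[C@@H]1C5(C)C; hydrogen peroxide OO
Why: Brown-type allylboration through a chair (Zimmerman–Traxler) transition state: the E-γ-boryl allylborane sets the anti relationship, the isopinocampheyl groups set the aldehyde face (12S), oxidation of the C–B bond with retention gives the 13R alcohol, and the alkaline peroxide also saponifies the acetate.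

Step 4
Reactants: 6 (2E,6E,10E,12S,13R)-3,7,11-trimethylpentadeca-2,6,10,14-tetraene-1,12,13-triol
Product: 7 (2E,6E,10E,12S,13R)-12,13-(isopropylidenedioxy)-3,7,11-trimethylpentadeca-2,6,10,14-tetraen-1-ol
Conditions: 2,2-dimethoxypropane, PPTS (cat.), CH2Cl2, rt; MeOH quench (cleaves any mixed ketal at O1)
Reagents that add atoms: 2,2-dimethoxypropane COC(C)(C)OC
Why: Acid-catalysed transketalization closes the cis-dioxolane on the 1,2-diol only and leaves the primary allylic alcohol free.

Step 5
Reactants: 7 (2E,6E,10E,12S,13R)-12,13-(isopropylidenedioxy)-3,7,11-trimethylpentadeca-2,6,10,14-tetraen-1-ol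
Product: 8 AGG alcohol [(2E,6E,10E,12S,13R)-12,13-(isopropylidenedioxy)-3,7,11,15-tetramethylhexadeca-2,6,10,14-tetraen-1-ol]
Conditions: 2-methylbut-2-ene (large excess), second-generation Grubbs catalyst RuCl2(=CHPh)(PCy3)(H2IMes) (5 mol %), CH2Cl2, 40 °C, sealed tube
Reagents that add atoms: 2-methylbut-2-ene CC=C(C)C
Why: Olefin cross-metathesis of the only monosubstituted alkene with 2-methylbut-2-ene installs the isopropylidene terminus; the trisubstituted chain alkenes are far slower partners and ring closure would have to give a cyclobutene.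

Step 6
Reactants: 8 AGG alcohol
Product: 10 AGG bromide, via allylic mesylate 9 (not isolated)
Conditions: MsCl, Et3N, THF, −40 °C; then LiBr, THF, −40 to 0 °C; used crude
Reagents that add atoms: lithium bromide [Li+].[Br-]
Why: Mesylation followed by SN2 displacement with bromide under non-acidic conditions should give the primary allylic bromide without allylic transposition or loss of the acetonide.

Step 7
Reactants: 11 methyl cyclopent-3-ene-1-carboxylate
Product: 13 methyl 4,4-dimethoxy-2-(2,2-dimethoxyethyl)butanoate, via dialdehyde 12 (not isolated)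
Conditions: O3, CH2Cl2/MeOH, −78 °C; Me2S; then HC(OMe)3, TsOH·H2O (cat.), MeOH, rt
Reagents that add atoms: methanol CO; trimethyl orthoformate COC(OC)OC
Why: Ozonolysis with reductive work-up opens the symmetric cyclopentene to the 1,5-dialdehyde, and acid-catalysed acetalization stores it as the bis(dimethyl acetal), which is stable to the enolate, hydride and Grignard steps that follow.

Step 8
Reactants: 13 methyl 4,4-dimethoxy-2-(2,2-dimethoxyethyl)butanoate; 10 AGG bromide
Product: 15 methyl 2-AGG-4,4-dimethoxy-2-(2,2-dimethoxyethyl)butanoate, via lithium enolate 14 (not isolated)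
Conditions: LiN(iPr)2, THF, −78 °C; DMPU; then 10, −78 to 0 °C
Reagents that add atoms: none
Why: SN2 alkylation of the ester enolate at the primary allylic bromide builds the quaternary carbon, which carries two identical arms and is therefore not yet a stereocentre.

Step 9
Reactants: 15 methyl 2-AGG-4,4-dimethoxy-2-(2,2-dimethoxyethyl)butanoate
Product: 16 2-AGG-4,4-dimethoxy-2-(2,2-dimethoxyethyl)butan-1-ol
Conditions: LiAlH4, THF, 0 °C
Reagents that add atoms: none
Why: Hydride reduction of the hindered methyl ester to the neopentyl alcohol leaves the acetals, the acetonide and the alkenes untouched.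

Step 10
Reactants: 16 2-AGG-4,4-dimethoxy-2-(2,2-dimethoxyethyl)butan-1-ol
Product: 17 2-AGG-4,4-dimethoxy-2-(2,2-dimethoxyethyl)butanal
Conditions: Dess–Martin periodinane, NaHCO3, CH2Cl2, rt
Reagents that add atoms: none
Why: Buffered Dess–Martin oxidation should give the non-enolizable neopentyl aldehyde without touching the acid-labile ketals.

Step 11
Reactants: 17 2-AGG-4,4-dimethoxy-2-(2,2-dimethoxyethyl)butanal
Product: 18 4-AGG-6,6-dimethoxy-4-(2,2-dimethoxyethyl)hex-1-yn-3-ol (both C3 epimers)
Conditions: HC≡CMgBr, THF, 0 °C to rt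
Reagents that add atoms: ethynylmagnesium bromide C#C[Mg]Br
Why: Grignard 1,2-addition of the small acetylide to the hindered aldehyde; the new carbinol centre is removed in the next step, so its configuration does not matter.

Step 12
Reactants: 18 4-AGG-6,6-dimethoxy-4-(2,2-dimethoxyethyl)hex-1-yn-3-ol
Product: 19 4-AGG-6,6-dimethoxy-4-(2,2-dimethoxyethyl)hex-1-yn-3-one
Conditions: Dess–Martin periodinane, NaHCO3, CH2Cl2, 0 °C
Reagents that add atoms: none
Why: Dess–Martin oxidation of the propargylic alcohol gives the terminal ynone under neutral, amine-free conditions that such Michael acceptors tolerate.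

Step 13
Reactants: 19 4-AGG-6,6-dimethoxy-4-(2,2-dimethoxyethyl)hex-1-yn-3-one
Product: 20 3-AGG-3-(prop-2-ynoyl)pentanedial
Conditions: TsOH·H2O (10 mol %), acetone/H2O (20:1), rt
Reagents that add atoms: water O
Why: Acid-catalysed acetal exchange with the solvent acetone should free both aldehydes while the same solvent holds the isopropylidene ketal in place by mass action, and the acid has no nucleophilic counter-ion that could add to the ynone.

Step 14
Reactants: 20 3-AGG-3-(prop-2-ynoyl)pentanedial
Product: 21 2-[(1S)-1-AGG-2,5-dioxocyclohex-3-en-1-yl]acetaldehyde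
Conditions: 20 dried azeotropically (toluene); cis-2-(pentafluorophenyl)-5a,10b-dihydro-4H,6H-indeno[2,1-b][1,2,4]triazolo[4,3-d][1,4]oxazin-2-ium tetrafluoroborate (20 mol %, its enantiomer chosen to give (1S)-21), KN(SiMe3)2 (18 mol %), toluene (0.02 M), 4 Å MS, 0 °C; AcOH quench at full conversion
Reagents that add atoms: none
Why: Proposed new method: the triazolylidene adds reversibly to either formyl group of 20 and proton transfer gives a Breslow (acyl-anion) intermediate, whose nucleophilic carbon attacks the terminal β-carbon of the ethynyl ketone; protonation of the allenolate at the α-carbon and loss of the carbene give the cis-ene-dione. The closest known reactions are the intramolecular Stetter reaction of aliphatic aldehydes with enone and enoate acceptors under aminoindanol triazolium catalysts, the use of such catalysts to desymmetrize prochiral substrates, and the 6-endo-dig conjugate cyclization of oxygen and carbon nucleophiles onto ynones; a terminal ynone acceptor combined with two diastereotopic aldehyde donors has not been shown. The six-membered ring closes 6-endo-dig, the only mode that joins the acyl carbon to the electrophilic β-carbon (5-exo-dig attack at the α-carbon is electronically mismatched). The quaternary carbon, prochiral in 20, becomes stereogenic because the chiral carbene makes the two diastereomeric C–C bond-forming transition states (one per arm) unequal; carbene addition and Breslow formation are reversible, so the choice is made in the irreversible C–C step (Curtin–Hammett), and the S descriptor of 21 is the same spatial arrangement as R in the target. The step needs chemoselectivity for the Stetter path over benzoin closure between the two arms and over a second closure of the spare arm onto the new ene-dione: benzoin addition is reversible whereas addition to the ynone is not, the electron-poor N-pentafluorophenyl catalyst favours conjugate addition, and the second closure would have to build a bridged bicyclo[2.2.2]- or [3.2.1]octanetrione through a boat-like transition state, so it should be slower and is held back by low temperature and the acid quench.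

Step 15
Reactants: 21 2-[(1S)-1-AGG-2,5-dioxocyclohex-3-en-1-yl]acetaldehyde
Product: 22 2-[(1R)-1-AGG-2,5-dioxocyclohex-3-en-1-yl]acetic acid
Conditions: NaClO2, NaH2PO4, 2-methylbut-2-ene, t-BuOH/H2O, 0 °C
Reagents that add atoms: sodium chlorite [Na+].[O-]Cl=O
Why: Pinnick oxidation converts only the aldehyde, with 2-methylbut-2-ene trapping HOCl so that the chain alkenes are spared; the quaternary centre is untouched (the descriptor changes by priority only).

Step 16
Reactants: 22 2-[(1R)-1-AGG-2,5-dioxocyclohex-3-en-1-yl]acetic acid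
Product: 23 methyl 2-[(1R)-1-AGG-2,5-dioxocyclohex-3-en-1-yl]acetate
Conditions: MeI, KHCO3, DMF, rt
Reagents that add atoms: iodomethane CI
Why: SN2 O-alkylation of the carboxylate with a base too weak to enolize the ene-dione.

Step 17
Reactants: 23 methyl 2-[(1R)-1-AGG-2,5-dioxocyclohex-3-en-1-yl]acetate
Product: 24 methyl 2-[(1R)-1-[(2E,6E,10E,12S,13R)-12,13-dihydroxy-3,7,11,15-tetramethylhexadeca-2,6,10,14-tetraen-1-yl]-2,5-dioxocyclohex-3-en-1-yl]acetate (target)
Conditions: AcOH/H2O (4:1), 40 °C
Reagents that add atoms: none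
Why: Acid-catalysed hydrolysis of the isopropylidene ketal through the oxocarbenium ion at the ketal carbon should be faster than ionization of the allylic C–O bonds and frees the anti-diol without touching C12 or C13.

**Compound list**

1 | (2E,6E)-farnesyl acetate | CC(=O)OC/C=C(\C)CC/C=C(\C)CCC=C(C)C | starting material
2 | (2E,6E,10E)-12-hydroxy-3,7,11-trimethyldodeca-2,6,10-trien-1-yl acetate | CC(=O)OC/C=C(\C)CC/C=C(\C)CC/C=C(\C)CO | intermediate
3 | (2E,6E,10E)-3,7,11-trimethyl-12-oxododeca-2,6,10-trien-1-yl acetate | CC(=O)OC/C=C(\C)CC/C=C(\C)CC/C=C(\C)C=O | intermediate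
4 | boron adduct: the 12R O-bis(isopinocampheyl)boryl ether of 5 that carries a 1,3,2-dioxaborinan-2-yl group at C13 in place of the hydroxyl (same spatial arrangement) | CC(=O)OC/C=C(\C)CC/C=C(\C)CC/C=C(\C)[C@H](OB([C@H]1C[C@H]2C[C@@H]([C@@H]1C)C2(C)C)[C@H]3C[C@H]4C[C@@H]([C@@H]3C)C4(C)C)[C@H](B5OCCCO5)C=C | intermediate (not isolated)
5 | (2E,6E,10E,12S,13R)-12,13-dihydroxy-3,7,11-trimethylpentadeca-2,6,10,14-tetraen-1-yl acetate | CC(=O)OC/C=C(\C)CC/C=C(\C)CC/C=C(\C)[C@H](O)[C@H](O)C=C | intermediate (not isolated)
6 | (2E,6E,10E,12S,13R)-3,7,11-trimethylpentadeca-2,6,10,14-tetraene-1,12,13-triol | OC/C=C(\C)CC/C=C(\C)CC/C=C(\C)[C@H](O)[C@H](O)C=C | intermediate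
7 | (2E,6E,10E,12S,13R)-12,13-(isopropylidenedioxy)-3,7,11-trimethylpentadeca-2,6,10,14-tetraen-1-ol | OC/C=C(\C)CC/C=C(\C)CC/C=C(\C)[C@@H]1OC(C)(C)O[C@@H]1C=C | intermediate
8 | AGG alcohol, (2E,6E,10E,12S,13R)-12,13-(isopropylidenedioxy)-3,7,11,15-tetramethylhexadeca-2,6,10,14-tetraen-1-ol | OC/C=C(\C)CC/C=C(\C)CC/C=C(\C)[C@@H]1OC(C)(C)O[C@@H]1C=C(C)C | intermediate
9 | AGG methanesulfonate | CS(=O)(=O)OC/C=C(\C)CC/C=C(\C)CC/C=C(\C)[C@@H]1OC(C)(C)O[C@@H]1C=C(C)C | intermediate (not isolated)
10 | AGG bromide | BrC/C=C(\C)CC/C=C(\C)CC/C=C(\C)[C@@H]1OC(C)(C)O[C@@H]1C=C(C)C | intermediate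
11 | methyl cyclopent-3-ene-1-carboxylate | COC(=O)C1CC=CC1 | starting material
12 | methyl 4-oxo-2-(2-oxoethyl)butanoate | COC(=O)C(CC=O)CC=O | intermediate (not isolated)
13 | methyl 4,4-dimethoxy-2-(2,2-dimethoxyethyl)butanoate | COC(=O)C(CC(OC)OC)CC(OC)OC | intermediate
14 | lithium enolate of 13 | [Li+].COC([O-])=C(CC(OC)OC)CC(OC)OC | intermediate (not isolated)
15 | methyl 2-AGG-4,4-dimethoxy-2-(2,2-dimethoxyethyl)butanoate | COC(=O)C(CC(OC)OC)(CC(OC)OC)C/C=C(\C)CC/C=C(\C)CC/C=C(\C)[C@@H]1OC(C)(C)O[C@@H]1C=C(C)C | intermediate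
16 | 2-AGG-4,4-dimethoxy-2-(2,2-dimethoxyethyl)butan-1-ol | OCC(CC(OC)OC)(CC(OC)OC)C/C=C(\C)CC/C=C(\C)CC/C=C(\C)[C@@H]1OC(C)(C)O[C@@H]1C=C(C)C | intermediate
17 | 2-AGG-4,4-dimethoxy-2-(2,2-dimethoxyethyl)butanal | O=CC(CC(OC)OC)(CC(OC)OC)C/C=C(\C)CC/C=C(\C)CC/C=C(\C)[C@@H]1OC(C)(C)O[C@@H]1C=C(C)C | intermediate
18 | 4-AGG-6,6-dimethoxy-4-(2,2-dimethoxyethyl)hex-1-yn-3-ol (both C3 epimers) | C#CC(O)C(CC(OC)OC)(CC(OC)OC)C/C=C(\C)CC/C=C(\C)CC/C=C(\C)[C@@H]1OC(C)(C)O[C@@H]1C=C(C)C | intermediate
19 | 4-AGG-6,6-dimethoxy-4-(2,2-dimethoxyethyl)hex-1-yn-3-one | C#CC(=O)C(CC(OC)OC)(CC(OC)OC)C/C=C(\C)CC/C=C(\C)CC/C=C(\C)[C@@H]1OC(C)(C)O[C@@H]1C=C(C)C | intermediate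
20 | 3-AGG-3-(prop-2-ynoyl)pentanedial | C#CC(=O)C(CC=O)(CC=O)C/C=C(\C)CC/C=C(\C)CC/C=C(\C)[C@@H]1OC(C)(C)O[C@@H]1C=C(C)C | intermediate
21 | 2-[(1S)-1-AGG-2,5-dioxocyclohex-3-en-1-yl]acetaldehyde | O=CC[C@@]1(C/C=C(\C)CC/C=C(\C)CC/C=C(\C)[C@@H]2OC(C)(C)O[C@@H]2C=C(C)C)CC(=O)C=CC1=O | intermediate
22 | 2-[(1R)-1-AGG-2,5-dioxocyclohex-3-en-1-yl]acetic acid | OC(=O)C[C@@]1(C/C=C(\C)CC/C=C(\C)CC/C=C(\C)[C@@H]2OC(C)(C)O[C@@H]2C=C(C)C)CC(=O)C=CC1=O | intermediate
23 | methyl 2-[(1R)-1-AGG-2,5-dioxocyclohex-3-en-1-yl]acetate | COC(=O)C[C@@]1(C/C=C(\C)CC/C=C(\C)CC/C=C(\C)[C@@H]2OC(C)(C)O[C@@H]2C=C(C)C)CC(=O)C=CC1=O | intermediate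
24 | methyl 2-[(1R)-1-[(2E,6E,10E,12S,13R)-12,13-dihydroxy-3,7,11,15-tetramethylhexadeca-2,6,10,14-tetraen-1-yl]-2,5-dioxocyclohex-3-en-1-yl]acetate | COC(=O)C[C@@]1(C/C=C(\C)CC/C=C(\C)CC/C=C(\C)[C@H](O)[C@H](O)C=C(C)C)CC(=O)C=CC1=O | target

**Count**

Total steps: 17. Longest linear sequence: 16 (steps 1–6, then 8–17).

**Steps most likely to fail**

Step 14 (labelled step). What may go wrong: closure of the spare formyl arm onto the new ene-dione, benzoin closure between the two arms, addition of the carbene to the ynone, or weak discrimination between the diastereotopic arms. The fallback uses known reactions only, sets out from 20 and comes back at 21. Hydroiodination of the ynone (LiI, AcOH, MeCN, rt) should give the (Z)-β-iodovinyl ketone F1. An intramolecular Nozaki–Hiyama–Kishi reaction (CrCl2, NiCl2 cat., DMF, high dilution) then closes the same ring bond onto either formyl group and should give the 4-hydroxycyclohex-2-enone F2 (stereoisomer mixture, in part as a bridged lactol). MnO2 in CH2Cl2 oxidizes the ring allylic alcohol to 21 and its epimer at the quaternary carbon F3. These two are diastereomers through the chain and would be separated by preparative HPLC on a chiral stationary phase; 21 then re-enters at step 15.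

Step 13. What may go wrong: partial loss of the acetonide during acetal exchange, or hydration and self-condensation of the 1,5-dialdehyde under acid. The fallback sets out from 19 and comes back at 24; it drops the diol protection on purpose. AcOH/H2O/THF (3:1:1) at 40 °C should cleave both acetals and the acetonide to the diol dialdehyde F4. The conditions of step 14 then close the ring to the diol aldehyde F5, the conditions of step 15 give the diol acid F6, and the conditions of step 16 give 24 directly, so that no protecting group is left for the end.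

Step 3. What may go wrong: low or reversed facial selectivity of the chiral borane on the α-branched enal, or incomplete oxidation of the hindered allylic boronate. The fallback sets out from 2 and comes back at 6; it replaces the stoichiometric borane by a catalytic coupling at the alcohol oxidation level. Iridium-catalysed transfer-hydrogenative anti-(α-benzoyloxy)allylation of the allylic alcohol 2 with prop-2-ene-1,1-diyl dibenzoate ([Ir(cod)Cl]2, the enantiomer of 5,5'-bis(diphenylphosphino)-4,4'-bi-1,3-benzodioxole that gives the 12S,13R series, 4-cyano-3-nitrobenzoic acid, Cs2CO3, THF, 90 °C) should give the anti 13-benzoate F7. K2CO3 in MeOH then removes the benzoate and the acetate to give 6.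

**Further compounds**

F1 | step 14 | 3-AGG-3-[(2Z)-3-iodoprop-2-enoyl]pentanedial | O=CCC(CC=O)(C/C=C(\C)CC/C=C(\C)CC/C=C(\C)[C@@H]1OC(C)(C)O[C@@H]1C=C(C)C)C(=O)/C=C\I
F2 | step 14 | 2-(1-AGG-5-hydroxy-2-oxocyclohex-3-en-1-yl)acetaldehyde (stereoisomer mixture at C1 and C5 of the ring) | O=CCC1(C/C=C(\C)CC/C=C(\C)CC/C=C(\C)[C@@H]2OC(C)(C)O[C@@H]2C=C(C)C)CC(O)C=CC1=O
F3 | step 14 | 2-[(1R)-1-AGG-2,5-dioxocyclohex-3-en-1-yl]acetaldehyde (epimer of 21 at the quaternary carbon) | O=CC[C@]1(C/C=C(\C)CC/C=C(\C)CC/C=C(\C)[C@@H]2OC(C)(C)O[C@@H]2C=C(C)C)CC(=O)C=CC1=O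
F4 | step 13 | 3-[(2E,6E,10E,12S,13R)-12,13-dihydroxy-3,7,11,15-tetramethylhexadeca-2,6,10,14-tetraen-1-yl]-3-(prop-2-ynoyl)pentanedial | C#CC(=O)C(CC=O)(CC=O)C/C=C(\C)CC/C=C(\C)CC/C=C(\C)[C@H](O)[C@H](O)C=C(C)C
F5 | step 13 | 2-[(1S)-1-[(2E,6E,10E,12S,13R)-12,13-dihydroxy-3,7,11,15-tetramethylhexadeca-2,6,10,14-tetraen-1-yl]-2,5-dioxocyclohex-3-en-1-yl]acetaldehyde | O=CC[C@@]1(C/C=C(\C)CC/C=C(\C)CC/C=C(\C)[C@H](O)[C@H](O)C=C(C)C)CC(=O)C=CC1=O
F6 | step 13 | 2-[(1R)-1-[(2E,6E,10E,12S,13R)-12,13-dihydroxy-3,7,11,15-tetramethylhexadeca-2,6,10,14-tetraen-1-yl]-2,5-dioxocyclohex-3-en-1-yl]acetic acid | OC(=O)C[C@@]1(C/C=C(\C)CC/C=C(\C)CC/C=C(\C)[C@H](O)[C@H](O)C=C(C)C)CC(=O)C=CC1=O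
F7 | step 3 | (2E,6E,10E,12S,13R)-13-(benzoyloxy)-12-hydroxy-3,7,11-trimethylpentadeca-2,6,10,14-tetraen-1-yl acetate | CC(=O)OC/C=C(\C)CC/C=C(\C)CC/C=C(\C)[C@H](O)[C@H](OC(=O)c1ccccc1)C=C
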